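**Plan**

Numbering (daucane): C1 = quaternary fusion carbon (CH3), C2/C3 = CH2CH2, C4 = C(OH)(i-Pr), C5 = fusion CH, C6 = CH–O-anisoyl, C7 = CH2, C8(CH3)=C9H, C10 = C=O; β = the face of the C1 methyl.
Cuts, in retrosynthetic order: the ester C–O at O6; C8–CH3 and C10=O (oxidative allylic transposition, back to a plain C9=C10 alkene); C6–O to C6–B; C4–C5 (opens the cyclopentane); C1–C2 (conjugate addition). This leaves 3-methylcyclohepta-2,4-dienone and a six-carbon Grignard fragment.
Forward: the seven-membered ring is bought as cycloheptane-1,3-dione and only decorated. The cyclopentane C1–C2–C3–C4–C5 is the last ring closed, by a SmI2 ketyl–alkene 5-exo cyclisation of the C4 ketone onto C5 of a C5=C6(Bpin) alkenyl boronate.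
Enabling feature: the O4–C4–C5–C6–O6 1,3-dioxygen array across fusion carbon C5, with 4-OH trans to C6 on the cyclopentane and i-Pr on the concave face. A chelated or equilibrating aldol closure should not give this arrangement, but it matches the anti transition state of a ketyl–olefin closure. Boron on C6 activates C5 and later becomes O6 with retention.
Stereochemistry: C1 comes from a copper-catalysed asymmetric conjugate addition. C5 (tether, cis fusion), C4 (anti ketyl transition state) and C6 (convex-face protonation, then stereoretentive C–B oxidation) are all relayed from C1 in the key step.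

Key step: step 8

Assumption: the sense of induction of the copper–NHC catalyst on dienone 6 is not known, so the ligand enantiomer that gives (R)-11 is taken; both enantiomers of the amino-alcohol-derived ligand are available.

**Route**

Step 1
Reactants: 1 cycloheptane-1,3-dione
Product: 2 3-(2-methylpropoxy)cyclohept-2-en-1-one
Conditions: i-BuOH, TsOH·H2O (cat), toluene, Dean–Stark, reflux
Reagents that add atoms: 2-methylpropan-1-ol, CC(C)CO
Why: Acid-catalysed condensation of the enolised 1,3-diketone with the alcohol under removal of water (vinylogous ester formation) differentiates the two carbonyl carbons, the future C1 and C6.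

Step 2
Reactants: 2 3-(2-methylpropoxy)cyclohept-2-en-1-one
Product: 4 3-(2-methylpropoxy)cyclohepta-2,6-dien-1-one, via lithium dienolate 3 (not isolated)
Conditions: LiN(i-Pr)2, THF, −78 °C; then N-tert-butylbenzenesulfinimidoyl chloride, −78 °C
Reagents that add atoms: none
Why: Kinetic deprotonation of a vinylogous ester takes place at the α′ carbon (future C10), and the enolate is dehydrogenated in one pot by the sulfinimidoyl chloride (attack at sulfur, then syn elimination), a known ketone-to-enone dehydrogenation that installs the future C9=C10 alkene.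

Step 3
Reactants: 4 3-(2-methylpropoxy)cyclohepta-2,6-dien-1-one
Product: 6 3-methylcyclohepta-2,4-dien-1-one, via lithium alkoxide 5 (not isolated)
Conditions: MeLi, Et2O, −78 °C; then 1 M HCl, THF, 0 °C to rt
Reagents that add atoms: methyllithium, [Li]C; water, O
Why: Stork–Danheiser transposition, in which 1,2-addition of MeLi to the cross-conjugated ketone is followed by acid hydrolysis of the enol ether with loss of the bis-allylic hydroxyl, moves the carbonyl to C6 and gives the linear dienone that carries the C1 methyl.

Step 4
Reactants: 7 4-methylpent-1-en-3-one (isopropyl vinyl ketone)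
Product: 8 2-(2-bromoethyl)-2-(propan-2-yl)-1,3-dioxolane
Conditions: HBr (g), HOCH2CH2OH, CH2Cl2, 0 °C to rt
Reagents that add atoms: hydrogen bromide, Br; ethane-1,2-diol, OCCO
Why: Conjugate hydrobromination of the enone and in situ acid-catalysed ketalisation is the standard preparation of β-bromo ketals and masks the future C4 ketone for the organometallic step.

Step 5
Reactants: 6 3-methylcyclohepta-2,4-dien-1-one; 8 2-(2-bromoethyl)-2-(propan-2-yl)-1,3-dioxolane
Product: 11 (R)-3-methyl-3-{2-[2-(propan-2-yl)-1,3-dioxolan-2-yl]ethyl}cyclohepta-1,4-dien-1-yl trifluoromethanesulfonate, via Grignard reagent 9 (not isolated), via magnesium enolate 10 (not isolated)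
Conditions: Mg, Et2O–THF, 30 °C (gives 9); 6, Cu(OTf)2 (cat), 1-(1-hydroxy-4-methylpentan-2-yl)-3-mesityl-4,5-dihydroimidazolium hexafluorophosphate (single enantiomer, NHC precursor, cat), Et2O, −30 °C, slow addition of 9; then N-(5-chloropyridin-2-yl)bis(trifluoromethanesulfonimide), THF–DMPU, −30 °C to rt
Reagents that add atoms: N-(5-chloropyridin-2-yl)bis(trifluoromethanesulfonimide), O=S(=O)(N(c1ccc(Cl)cn1)S(=O)(=O)C(F)(F)F)C(F)(F)F
Why: Copper–NHC-catalysed asymmetric conjugate addition of a Grignard reagent to a β-substituted cyclic dienone, a reaction type known to go 1,4 rather than 1,6 and to build quaternary centres, sets C1 under catalyst control, and O-sulfonylation of the regiodefined enolate fixes the C5=C6 double bond on the hindered side, where enolisation of a free C6 ketone would not place it.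

Step 6
Reactants: 11 (R)-3-methyl-3-{2-[2-(propan-2-yl)-1,3-dioxolan-2-yl]ethyl}cyclohepta-1,4-dien-1-yl trifluoromethanesulfonate
Product: 12 (R)-3-methyl-3-(4-methyl-3-oxopentyl)cyclohepta-1,4-dien-1-yl trifluoromethanesulfonate
Conditions: 1 M HCl, THF, rt
Reagents that add atoms: water, O
Why: Acid hydrolysis of the dioxolane frees the C4 ketone, while the alkenyl triflate, the two ring alkenes and the quaternary centre are inert to dilute acid.

Step 7
Reactants: 12 (R)-3-methyl-3-(4-methyl-3-oxopentyl)cyclohepta-1,4-dien-1-yl trifluoromethanesulfonate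
Product: 13 4-methyl-1-[(1R)-1-methyl-3-(4,4,5,5-tetramethyl-1,3,2-dioxaborolan-2-yl)cyclohepta-2,6-dien-1-yl]pentan-3-one
Conditions: B2pin2, PdCl2(PPh3)2 (cat), PPh3, KOPh, toluene, 50 °C
Reagents that add atoms: bis(pinacolato)diboron, CC1(C)OB(OC1(C)C)B1OC(C)(C)C(C)(C)O1
Why: Miyaura borylation of an alkenyl triflate exchanges OTf for Bpin at C6 without moving the double bond, and the weak phenoxide base leaves the dialkyl ketone untouched.

Step 8
Reactants: 13 4-methyl-1-[(1R)-1-methyl-3-(4,4,5,5-tetramethyl-1,3,2-dioxaborolan-2-yl)cyclohepta-2,6-dien-1-yl]pentan-3-one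
Product: 14 (3R,3aS,4S,8aR)-8a-methyl-3-(propan-2-yl)-4-(4,4,5,5-tetramethyl-1,3,2-dioxaborolan-2-yl)-1,2,3,3a,4,5,6,8a-octahydroazulen-3-ol (cis-fused; 4-OH β, H5 β, H6 β, C6–Bpin α, C9=C10 alkene)
Conditions: SmI2 (2.5 equiv), HMPA, t-BuOH, THF, −78 to 0 °C
Reagents that add atoms: none
Why: Proposed new method: single-electron transfer from SmI2–HMPA to the isopropyl ketone of 13 gives a samarium ketyl at C4 that adds to C5 of the C5=C6(Bpin) alkene, and the α-boryl radical at C6, stabilised by the empty p orbital on boron, takes up a second electron to give an α-boryl organosamarium that t-BuOH protonates. The closest known reaction types are the SmI2 ketyl–olefin cyclisation of ketones onto acrylates or unactivated alkenes and the Giese-type addition of nucleophilic alkyl and α-oxy radicals to alkenyl boronic esters with reduction and protonation of the α-boryl radical; only their combination is new. The one ring closed is the cyclopentane C1–C2–C3–C4–C5, by radical 5-exo-trig attack through the tether C1–C2–C3. C5 is fixed by the tether, which reaches only the ring face that carries C2, so the fusion is cis (H5 syn to the C1 methyl); C4 is fixed by the usual anti transition state, in which the bulky, electron-rich O–Sm(HMPA)n group points away from the C5=C6 bond and ends trans to C6 with the isopropyl group on the concave face; C6 is fixed by protonation from the convex β face, which leaves boron α and cis to C4. The step needs site selectivity between the two ring alkenes that flank C1 (C5=C6 and C9=C10, both within 5-exo reach) and preference for cyclisation over plain ketone reduction; the boryl group secures both by lowering the LUMO of C5=C6 for the nucleophilic ketyl, while C9=C10 stays unactivated and no reducible enone is yet present.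

Step 9
Reactants: 14 bicyclic boronate
Product: 15 (3R,3aR,4S,8aR)-8a-methyl-3-(propan-2-yl)-1,2,3,3a,4,5,6,8a-octahydroazulene-3,4-diol
Conditions: 30% H2O2, aq NaOH, THF, 0 °C
Reagents that add atoms: hydrogen peroxide, OO
Why: Oxidation of the secondary alkyl boronic ester proceeds by 1,2-migration of C6 from boron to oxygen with retention, so the activating group becomes the α hydroxyl at C6, and no base-sensitive group is present at this stage.

Step 10
Reactants: 15 diol
Product: 16 (3R,3aR,4S,8aR)-3-hydroxy-8a-methyl-3-(propan-2-yl)-1,2,3,3a,4,5,6,8a-octahydroazulen-4-yl 4-methoxybenzoate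
Conditions: 4-MeOC6H4COCl, Et3N, DMAP (cat), CH2Cl2, rt
Reagents that add atoms: 4-methoxybenzoyl chloride, COc1ccc(cc1)C(Cl)=O
Why: DMAP-catalysed acylation takes the secondary C6 alcohol, because the tertiary C4 alcohol flanked by the isopropyl group is too hindered to compete.

Step 11
Reactants: 16 anisate
Product: 17 (3R,3aR,4S,8aR)-3-hydroxy-8a-methyl-6-oxo-3-(propan-2-yl)-1,2,3,3a,4,5,6,8a-octahydroazulen-4-yl 4-methoxybenzoate
Conditions: Rh2(cap)4 (dirhodium tetrakis(caprolactamate), cat), 70% aq t-BuOOH, 1,2-dichloroethane, 40 °C, no added base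
Reagents that add atoms: tert-butyl hydroperoxide, CC(C)(C)OO
Why: Dirhodium-catalysed allylic oxidation with t-BuOOH should be regiospecific because C8 holds the only allylic C–H bonds (the other allylic atom, C1, is quaternary), and the base-free variant spares the β-acyloxy ketone that is formed.

Step 12
Reactants: 17 enone
Product: 18 (3R,3aR,4S,8aR)-3,6-dihydroxy-6,8a-dimethyl-3-(propan-2-yl)-1,2,3,3a,4,5,6,8a-octahydroazulen-4-yl 4-methoxybenzoate (C8 carbinol configuration left open, since it is erased in step 13)
Conditions: MeLi, CeCl3, THF, −78 °C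
Reagents that add atoms: methyllithium, [Li]C
Why: 1,2-Addition of an organocerium reagent, whose low basicity and high oxophilicity favour attack at the C8 ketone over enolisation with β-elimination of anisate and over attack at the aryl ester, brings in the last carbon, and the new carbinol centre needs no control.

Step 13
Reactants: 18 tertiary allylic alcohol
Product: 19 (3R,3aR,4S,8aS)-3-hydroxy-6,8a-dimethyl-8-oxo-3-(propan-2-yl)-1,2,3,3a,4,5,8,8a-octahydroazulen-4-yl 4-methoxybenzoate (target)
Conditions: pyridinium chlorochromate (C5H5NH)[CrO3Cl], NaOAc, 4 Å MS, CH2Cl2, rt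
Reagents that add atoms: pyridinium chlorochromate, [O-][Cr](=O)(=O)Cl.c1cc[nH+]cc1
Why: Babler–Dauben oxidative transposition, in which the chromate ester of the tertiary allylic alcohol shifts [3,3] to C10 and is oxidised there, gives the C8(CH3)=C9–C10=O enone, while the non-allylic tertiary C4 alcohol and the ester are inert.

**Compound list**

1 | cycloheptane-1,3-dione | O=C1CCCCC(=O)C1 | starting material
2 | 3-(2-methylpropoxy)cyclohept-2-en-1-one | CC(C)COC1=CC(=O)CCCC1 | intermediate
3 | lithium dienolate of 2 (deprotonated at the α′ carbon) | CC(C)COC1=CC(O[Li])=CCCC1 | intermediate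
4 | 3-(2-methylpropoxy)cyclohepta-2,6-dien-1-one | CC(C)COC1=CC(=O)C=CCC1 | intermediate
5 | lithium 1-methyl-3-(2-methylpropoxy)cyclohepta-2,6-dien-1-olate | CC(C)COC1=CC(C)(O[Li])C=CCC1 | intermediate
6 | 3-methylcyclohepta-2,4-dien-1-one | CC1=CC(=O)CCC=C1 | intermediate
7 | 4-methylpent-1-en-3-one | CC(C)C(=O)C=C | starting material
8 | 2-(2-bromoethyl)-2-(propan-2-yl)-1,3-dioxolane | CC(C)C1(CCBr)OCCO1 | intermediate
9 | 2-[2-(propan-2-yl)-1,3-dioxolan-2-yl]ethylmagnesium bromide | CC(C)C1(CC[Mg]Br)OCCO1 | intermediate
10 | (R)-bromomagnesium enolate from 1,4-addition of 9 to 6 | CC(C)C1(CC[C@]2(C)C=CCCC(O[Mg]Br)=C2)OCCO1 | intermediate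
11 | (R)-3-methyl-3-{2-[2-(propan-2-yl)-1,3-dioxolan-2-yl]ethyl}cyclohepta-1,4-dien-1-yl triflate | CC(C)C1(CC[C@]2(C)C=CCCC(OS(=O)(=O)C(F)(F)F)=C2)OCCO1 | intermediate
12 | (R)-3-methyl-3-(4-methyl-3-oxopentyl)cyclohepta-1,4-dien-1-yl triflate | CC(C)C(=O)CC[C@]1(C)C=CCCC(OS(=O)(=O)C(F)(F)F)=C1 | intermediate
13 | 4-methyl-1-[(1R)-1-methyl-3-(pinacolatoboryl)cyclohepta-2,6-dien-1-yl]pentan-3-one | CC(C)C(=O)CC[C@]1(C)C=CCCC(B2OC(C)(C)C(C)(C)O2)=C1 | intermediate
14 | cis-fused bicyclic boronate (4-OH β, H5 β, C6–Bpin α, C9=C10) | CC1(C)OB(OC1(C)C)[C@H]1CCC=C[C@@]2(C)CC[C@@](O)(C(C)C)[C@@H]12 | intermediate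
15 | (3R,3aR,4S,8aR)-8a-methyl-3-(propan-2-yl)-1,2,3,3a,4,5,6,8a-octahydroazulene-3,4-diol | O[C@H]1CCC=C[C@@]2(C)CC[C@@](O)(C(C)C)[C@@H]12 | intermediate
16 | C6 4-methoxybenzoate of 15 | COc1ccc(cc1)C(=O)O[C@H]1CCC=C[C@@]2(C)CC[C@@](O)(C(C)C)[C@@H]12 | intermediate
17 | C8-oxo-C9=C10 enone | COc1ccc(cc1)C(=O)O[C@H]1CC(=O)C=C[C@@]2(C)CC[C@@](O)(C(C)C)[C@@H]12 | intermediate
18 | C8 tertiary allylic alcohol (C8 configuration open) | COc1ccc(cc1)C(=O)O[C@H]1CC(C)(O)C=C[C@@]2(C)CC[C@@](O)(C(C)C)[C@@H]12 | intermediate
19 | CNP0301380.1 | COc1ccc(cc1)C(=O)O[C@H]1CC(C)=CC(=O)[C@@]2(C)CC[C@@](O)(C(C)C)[C@@H]12 | target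

**Step count**

Total step count: 13. Longest linear sequence: 12 (steps 1–3 and 5–13).

**Steps most likely to fail**

Step 8. The ketyl may be reduced to the secondary alcohol before it cyclises, it may add to the unactivated C9=C10 alkene, or protonation at C6 may take place from the concave face. The fallback uses only known chemistry; it sets out from 12 and comes back at 15.
- Palladium-catalysed methoxycarbonylation of the alkenyl triflate (Pd(OAc)2, dppp, CO, MeOH, Et3N, DMF) should give the methyl cycloheptadienecarboxylate F1.
- Its α,β-unsaturated ester is the classical acceptor for a SmI2/t-BuOH ketyl–enoate 5-exo cyclisation. This should give the cis-fused hydroxy ester F2, with the same control at C4 and C5 and with C6 left open.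
- Reduction with i-Bu2AlH gives the aldehyde F3.
- Copper-catalysed aerobic deformylation of this α-branched aldehyde (Cu(OAc)2, 2,2′-bipyridine, DABCO, O2, DMF) gives the β-hydroxy ketone F4.
- Hydride delivery from the convex face with Li(s-Bu)3BH gives diol 15.

Step 5. Competing 1,6-addition at C9, weak facial selectivity with the functionalised Grignard reagent and slow O-sulfonylation of the magnesium enolate are the dangers. The fallback forms the other exocyclic bond at C1; it sets out from 4 and 9 and comes back at 11.
- Stork–Danheiser transposition of 4 with 9 in place of MeLi, with buffered acidic work-up that spares the dioxolane, should give the chain-bearing dienone F5.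
- A copper-catalysed asymmetric conjugate addition of Me3Al (Cu(OTf)2, chiral phosphoramidite, Et2O, −30 °C) delivers the small methyl group to C1.
- The dimethylaluminium enolate F6, activated with MeLi, is sulfonylated with the same triflimide to give 11.

Step 12. Enolisation of the β-acyloxy ketone with loss of anisate, or addition to the ester, may overtake addition at C8. The fallback avoids carbanionic reagents; it sets out from 17 and comes back at 18.
- Non-basic Takai–Lombardo methylenation (Zn, CH2Br2, TiCl4, THF) should give the cross-conjugated triene-free exocyclic diene F7.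
- Mukaiyama hydration (Mn(dpm)3, PhSiH3, O2, i-PrOH, then PPh3) starts by hydrogen-atom transfer to the terminal CH2. It should give 18 together with the C10 secondary allylic alcohol F8.
- The oxidant of step 13 converts both 18 and F8 to 19.

**Further compounds**

F1 | step 8 | methyl (R)-3-methyl-3-(4-methyl-3-oxopentyl)cyclohepta-1,4-diene-1-carboxylate | CC(C)C(=O)CC[C@]1(C)C=CCCC(C(=O)OC)=C1
F2 | step 8 | cis-fused C6 methyl ester, 4-OH β, H5 β, C6 open | COC(=O)C1CCC=C[C@@]2(C)CC[C@@](O)(C(C)C)[C@@H]12
F3 | step 8 | corresponding C6 carbaldehyde | O=CC1CCC=C[C@@]2(C)CC[C@@](O)(C(C)C)[C@@H]12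
F4 | step 8 | C6 ketone (β-hydroxy ketone), cis-fused | O=C1CCC=C[C@@]2(C)CC[C@@](O)(C(C)C)[C@@H]12
F5 | step 5 | 3-{2-[2-(propan-2-yl)-1,3-dioxolan-2-yl]ethyl}cyclohepta-2,4-dien-1-one | CC(C)C1(CCC2=CC(=O)CCC=C2)OCCO1
F6 | step 5 | (R)-dimethylaluminium enolate from methyl addition to F5 | CC(C)C1(CC[C@]2(C)C=CCCC(O[Al](C)C)=C2)OCCO1
F7 | step 12 | C8-methylidene C9=C10 diene | COc1ccc(cc1)C(=O)O[C@H]1CC(=C)C=C[C@@]2(C)CC[C@@](O)(C(C)C)[C@@H]12
F8 | step 12 | C10 secondary allylic alcohol with C8(CH3)=C9 (C10 open) | COc1ccc(cc1)C(=O)O[C@H]1CC(C)=CC(O)[C@@]2(C)CC[C@@](O)(C(C)C)[C@@H]12
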